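Add up the amounts first. The readings are of target, so whatever falls short of the substrate charged is unaccounted for: the red plateau reads 87.7%, a loss of 12.3%, and the blue plateau reads 75.0%, a loss of 25.0%.

| flask | substrate | temperature | remark | time |
|---|---|---|---|---|
| red | 0.070 M | −10 °C | run made earlier |  |
| blue | 0.11 M | 23 °C | run made earlier |  |
| north-west | 0.050 M | −25 °C |  | 12 d |
| north | 0.050 M |  | at 35 °C until 4.0 d, from then on at −25 °C | 12 d |
| north-east | 0.050 M | 35 °C |  | 12 d |
| south-east | 0.050 M | 5 °C |  | 12 d |

red run (percent of the substrate charged): time / d: target / % = 0.625: 35.2; 1.04: 53.0; 2.08: 87.5; 4.00: 87.1; 8.00: 88.5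

blue run (percent of the substrate charged): time / h: target / % = 3.00: 75.4; 4.00: 74.8; 8.00: 75.0; 20.0: 74.6; 30.0: 75.1

(readings scatter by 1 percentage point)

- the best flask by amount of target, in percent of the substrate charged; "all alike" if 1.5 percentage points covers them all (north-west / north / north-east / south-east / all alike)
- amount of target at the end, in percent of the substrate charged, north-west
- amount of target at the end, in percent of the substrate charged, north
- amount of target at the end, in percent of the substrate charged, north-east
- amount of target at the end, in percent of the substrate charged, south-east

Turn the temperature first. By hand, if a plateau were the equilibrium of a first-order step, the approach to it would be exponential. Test that on the red run: its first reading gives a rate constant of 0.821 d⁻¹, which predicts 71.8% at 2.08 d, but the reading there is 87.5%, higher by far more than the scatter of 1 percentage point. So read the red rise as steady (zero-order), at about 0.0357 M d⁻¹ of target, ending abruptly in a finished yield. Read temperature as changing the pace, though the blue run differs from the red run in charge as well: the blue run made target at a mean of at least 0.664 M d⁻¹, faster than the red run.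

Turn the time next. At the red pace, 0.050 M takes 1.40 d, so the 12 d allow north-west, at −25 °C, a slowing of 8.56-fold. Reckon north-west as finished, on the assumption that the cold slows the pace by less than that.

Turn the charge last. Red and blue differ in both charge and temperature, so this is a choice: lay their difference in loss on the charge. Take the power of the charge by which the lost share grows, the logarithm of the loss ratio over that of the charge ratio: it reads 1.57, and this is the loss exponent. At 0.050 M it gives a loss of 7.25%, so reckon 92.8% for north-west, north, north-east and south-east alike.

The forecast differs. It says the plateaus “suggest a reversible, exothermic equilibrium”, gives 75% for north-west, 84% for north, 69.5% for north-east and 82.5% for south-east, and names north as best.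

The flasks give 93.0% for north-west, 92.4% for north, 92.4% for north-east and 92.7% for south-east, so the verdict is all alike: the spread of 0.6 points is smaller than the margin of 1.5 points. North-west still held 0.025% of its substrate at the end. The loss of 7.25% from the exponent stands beside side product of 6.99% in north-west and 7.61% in north, where side product counts as two in the percentage, as it holds that many.

    substrate → target, rate k1*[substrate]/(1 + ([substrate]/sat1)) (1.53 mM, k = 0.122 min⁻¹, Ea = 76.0 kJ mol⁻¹)
    2 substrate → homo dimer (k = 8.95 × 10⁻⁶ M⁻¹ min⁻¹, Ea = 82.0 kJ mol⁻¹)
    substrate + target → side product (k = 0.0168 M⁻¹ min⁻¹, Ea = 77.0 kJ mol⁻¹)
    (constants at 5 °C)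

Now try the neighbour of north charged with 0.030 M of substrate: the exponent gives a loss of 3.25%, hence 96.8% of target. The computed flask gives 96.9% of target and 3.10% of side product.

(All runs are simulated with constants of no real substance; noise was put on by code.)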